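**Plan**

- Carotenoid numbering is used in the plan and in all Why lines: ring C1 (CMe2) to C6 (ring carbon carrying the exocyclic alkene), chain C7–C15, primes for the second half.
- Cuts: (a) C11–C12 and C11'–C12', taking the central tetraene back to a 12,12'-diol across the triene of the commercial C10 dialdehyde (reductive 1,8-elimination); (b) the C3–O stereocentre back to the ring ketone; (c) ring bond C1–C6; (d) C6=C7 (γ-aldol condensation of phorone with a C6 enynal).
- Enabling feature: ring atoms C1–C6 with O on C3, a methyl on C5 and CMe2 on C1 are a phorone unit, and the exocyclic C6=C7 is the γ,δ double bond of its cross-conjugated dienone. A nucleophile added at C7 turns C1=C2–C3(O−)=C4–C5=C6 into a 3-oxidohexatriene whose termini are C1 and C6.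
- Forward: end-group chain first (oxidation, γ-aldol condensation); then the ring by phosphine-triggered 1,6-addition/6π-electrocyclisation/elimination; then CBS reduction and silylation; then two-directional C15 + C10 + C15 union, reductive elimination and desilylation.
- Stereochemistry: C3 and C3' (S) from (R)-CBS reduction of the ring enone (alkenyl branch as the large group); 6E/6'E from thermodynamic control in the key step; chain E bonds from E building blocks and a thermodynamically controlled reductive elimination.

Key step: step 3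

Assumption: (2E)-3-methylpent-2-en-4-yn-1-ol, phorone and (2E,4E,6E)-2,7-dimethylocta-2,4,6-trienedial are taken as commercial, and geometrical isomers about C6=C7 and in the chain are taken to equilibrate to the all-E form at the end, as is usual for carotenoids.

**Step 1**
Reactants: 1 (2E)-3-methylpent-2-en-4-yn-1-ol
Product: 2 (2E)-3-methylpent-2-en-4-ynal
Conditions: MnO2 (10 equiv), CH2Cl2, rt; filter and use the solution directly
Reagents that add atoms: none
Why: Activated MnO2 oxidises the allylic alcohol chemoselectively to the enal without touching the alkyne or the E double bond (allylic oxidation).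

**Step 2**
Reactants: 2 (2E)-3-methylpent-2-en-4-ynal; 3 phorone (2,6-dimethylhepta-2,5-dien-4-one, 4 equiv)
Product: 5 (7E,9E)-2,6,10-trimethyldodeca-2,5,7,9-tetraen-11-yn-4-one (5E/5Z mixture), via vinylogous aldol adduct 4 (not isolated)
Conditions: KOH (0.2 equiv), EtOH, 0 °C to rt, slow addition of 2
Reagents that add atoms: none
Why: Hydroxide reversibly forms the cross-conjugated trienolate of phorone at a γ-methyl group, its terminal carbon adds to the aldehyde and the adduct loses water by E1cB (vinylogous Claisen–Schmidt aldol condensation); the new C6=C7 bond forms E under thermodynamic control, the C4=C5 geometry is left open because step 3 erases it, and excess phorone suppresses double condensation.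

**Step 3**
Reactants: 5 (7E,9E)-2,6,10-trimethyldodeca-2,5,7,9-tetraen-11-yn-4-one (5E/5Z mixture)
Product: 8 (4E)-3,5,5-trimethyl-4-[(2E)-3-methylpent-2-en-4-yn-1-ylidene]cyclohex-2-en-1-one, via phosphonium dienolate 6 (not isolated), via cyclised phosphonium enolate 7 (not isolated)
Conditions: PMe3 (0.3 equiv, 1 M in toluene), tert-amyl alcohol, 0.02 M, 60 °C, argon
Reagents that add atoms: none
Why: Proposed new method: PMe3 adds reversibly to the only unsubstituted acceptor carbon, C7 (1,6-addition), which turns C4=C5 and C6=C7 into single bonds and gives the 3-oxidohexa-1,3,5-triene 6 (C1=C2–C3(O−)=C4–C5=C6), whose disrotatory thermal 6π-electrocyclisation joins C6 to C1 (formally a 6-endo-trig vinylogous Michael addition onto the β,β-dimethyl enone terminus) and closes the six-membered ring with its quaternary C1; proton transfer from C6 to C2 through the alcohol solvent and E1cB loss of PMe3 from C7 of 7 then return the C6=C7 bond as the exocyclic alkene. The closest known reaction types are the phosphine-catalysed intramolecular Rauhut–Currier cycloisomerisation of bis-enones and the base-induced closure of phorone to isophorone through its trienolate, here merged in a vinylogous sense within one cross-conjugated dienone. No stereocentre survives (C6 and C7 are stereogenic only in 6 and 7), and the one stereo element formed, the C6=C7 geometry, is under thermodynamic control because PMe3 adds reversibly to C7 of the product too, so that 6E (chain beside CMe2 and away from the in-plane C5 methyl group) should prevail. Both geometrical isomers of 5 at C4=C5 and at C6=C7 give the same 6, so the mixture from step 2 converges. The selectivity needed is for C6 as the nucleophile over the trienolates that a base would form at the C5 or C1 methyl groups and over intermolecular coupling, and it is secured by a neutral, non-basic phosphine that cannot deprotonate a γ-methyl group, by the full substitution of the β-carbons C1 and C5, which leaves only C7 (or the remoter C9 and C11, whose adducts carry the same C5=C6 donor) open to attack, and by high dilution.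

**Step 4**
Reactants: 8 (4E)-3,5,5-trimethyl-4-[(2E)-3-methylpent-2-en-4-yn-1-ylidene]cyclohex-2-en-1-one
Product: 9 (1S,4E)-3,5,5-trimethyl-4-[(2E)-3-methylpent-2-en-4-yn-1-ylidene]cyclohex-2-en-1-ol
Conditions: (R)-2-methyl-CBS-oxazaborolidine (0.2 equiv), catecholborane (1.8 equiv), toluene, −78 °C; MeOH, then aq. NaOH wash
Reagents that add atoms: none
Why: Corey–Bakshi–Shibata reduction: the ketone binds to the boron of the (R)-oxazaborolidine anti to the conjugated alkenyl branch (large group, C4 side) and hydride from the nitrogen-bound catecholborane is delivered to the face that gives the (S)-carbinol at C3, with 1,2-selectivity and no hydroboration of the alkyne at −78 °C.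

**Step 5**
Reactants: 9 (1S,4E)-3,5,5-trimethyl-4-[(2E)-3-methylpent-2-en-4-yn-1-ylidene]cyclohex-2-en-1-ol
Product: 10 tert-butyl(dimethyl){[(1S,4E)-3,5,5-trimethyl-4-[(2E)-3-methylpent-2-en-4-yn-1-ylidene]cyclohex-2-en-1-yl]oxy}silane
Conditions: TBSCl (1.3 equiv), imidazole (2.5 equiv), DMF, 0 °C to rt
Reagents that add atoms: tert-butyldimethylsilyl chloride CC(C)(C)[Si](C)(C)Cl
Why: Standard silylation of the secondary allylic alcohol; the TBS ether keeps the ionisable C3–O bond and the O–H out of the organometallic and titanium steps.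

**Step 6**
Reactants: 10 TBS ether of 9 (2.4 equiv); 11 (2E,4E,6E)-2,7-dimethylocta-2,4,6-trienedial (1.0 equiv)
Product: 14 C40 12,12'-diol bis-TBS ether (both C12 epimers), via alkenylzirconocene chloride 12 (not isolated), via alkenyl(methyl)zinc 13 (not isolated)
Conditions: Cp2Zr(H)Cl (2.5 equiv), CH2Cl2, rt; Me2Zn (2.4 equiv), −65 °C; then 11, 0 °C; aq. NaHCO3
Reagents that add atoms: none
Why: Syn hydrozirconation of the terminal alkyne places zirconium on C11 and gives the (10E)-dienylzirconocene, transmetalation to zinc gives an alkenylzinc that adds 1,2 to both formyl groups of the dialdehyde (alkenylzirconocene–zinc aldehyde addition); the configuration of the two new carbinol centres is irrelevant because step 7 removes them.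

**Step 7**
Reactants: 14 C40 12,12'-diol bis-TBS ether
Product: 15 (3S,3'S)-eschscholtzxanthin bis-TBS ether
Conditions: low-valent titanium from TiCl3 and LiAlH4 (2:1), THF, 0 °C to rt
Reagents that add atoms: none
Why: Low-valent titanium binds both alkoxides and cleaves both C–O bonds with electron transfer, so that the triene between C12 and C12' shifts to the C12=C13–C14=C15–C15'=C14'–C13'=C12' tetraene (McMurry-type reductive elimination of a vinylogous diol, the 1,8-vinylog of the 2-ene-1,4-diol to 1,3-diene case); both carbinol epimers converge and the new double bonds should form E under thermodynamic control.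

**Step 8**
Reactants: 15 (3S,3'S)-eschscholtzxanthin bis-TBS ether
Product: 16 (3S,3'S,6E,6'E)-4',5'-didehydro-4,5'-retro-β,β-carotene-3,3'-diol (eschscholtzxanthin)
Conditions: TBAF (3 equiv), THF, 0 °C to rt; crystallisation from CH2Cl2/hexane, with thermal Z to E equilibration in refluxing heptane if needed
Reagents that add atoms: none
Why: Fluoride cleaves both silyl ethers under non-acidic conditions, which avoids ionisation of the polyene-conjugated allylic C3–O bonds and leaves the (3S,3'S) centres untouched, and crystallisation should deliver the all-E isomer.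

**Compound list**

1 | (2E)-3-methylpent-2-en-4-yn-1-ol | OC/C=C(C)/C#C | starting material
2 | (2E)-3-methylpent-2-en-4-ynal | O=C/C=C(C)/C#C | intermediate
3 | phorone, 2,6-dimethylhepta-2,5-dien-4-one | CC(C)=CC(=O)C=C(C)C | starting material
4 | (9E)-8-hydroxy-2,6,10-trimethyldodeca-2,5,9-trien-11-yn-4-one (racemic; 5E drawn, 5E/5Z mixture) | CC(C)=CC(=O)/C=C(C)/CC(O)/C=C(C)/C#C | intermediate
5 | (5E,7E,9E)-2,6,10-trimethyldodeca-2,5,7,9-tetraen-11-yn-4-one (5E drawn, used as 5E/5Z mixture) | CC(C)=CC(=O)/C=C(C)/C=C/C=C(C)/C#C | intermediate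
6 | 2,6,10-trimethyl-8-(trimethylphosphaniumyl)dodeca-2,4,6,9-tetraen-11-yn-4-olate (zwitterion, racemic, reactive geometry drawn) | CC(C)=C/C([O-])=C\C(C)=C\C(/C=C(C)/C#C)[P+](C)(C)C | intermediate
7 | 3,3,5-trimethyl-4-[(2E)-3-methyl-1-(trimethylphosphaniumyl)pent-2-en-4-yn-1-yl]cyclohexa-1,5-dien-1-olate (zwitterion, diastereomer mixture) | CC1=CC([O-])=CC(C)(C)C1C(/C=C(C)/C#C)[P+](C)(C)C | intermediate
8 | (4E)-3,5,5-trimethyl-4-[(2E)-3-methylpent-2-en-4-yn-1-ylidene]cyclohex-2-en-1-one | CC1=CC(=O)CC(C)(C)\C1=C/C=C(C)/C#C | intermediate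
9 | (1S,4E)-3,5,5-trimethyl-4-[(2E)-3-methylpent-2-en-4-yn-1-ylidene]cyclohex-2-en-1-ol | CC1=C[C@@H](O)CC(C)(C)\C1=C/C=C(C)/C#C | intermediate
10 | tert-butyl(dimethyl){[(1S,4E)-3,5,5-trimethyl-4-[(2E)-3-methylpent-2-en-4-yn-1-ylidene]cyclohex-2-en-1-yl]oxy}silane | CC1=C[C@@H](O[Si](C)(C)C(C)(C)C)CC(C)(C)\C1=C/C=C(C)/C#C | intermediate
11 | (2E,4E,6E)-2,7-dimethylocta-2,4,6-trienedial | O=C/C(C)=C/C=C/C=C(C)/C=O | starting material
12 | chlorobis(cyclopentadienyl)[(1E,3E)-dienyl]zirconium from 10, zirconium on C11 | CC1=C[C@@H](O[Si](C)(C)C(C)(C)C)CC(C)(C)\C1=C/C=C(C)/C=C/[Zr](Cl)(C2C=CC=C2)C2C=CC=C2 | intermediate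
13 | methyl[(1E,3E)-dienyl]zinc from 12, zinc on C11 | CC1=C[C@@H](O[Si](C)(C)C(C)(C)C)CC(C)(C)\C1=C/C=C(C)/C=C/[Zn]C | intermediate
14 | C40 12,12'-diol with retro end groups, 3,3'-bis-TBS ether, (3S,3'S), both C12 epimers | CC1=C[C@@H](O[Si](C)(C)C(C)(C)C)CC(C)(C)\C1=C/C=C(C)/C=C/C(O)/C(C)=C/C=C/C=C(C)/C(O)/C=C/C(C)=C/C=C1/C(C)=C[C@@H](O[Si](C)(C)C(C)(C)C)CC1(C)C | intermediate
15 | (3S,3'S)-eschscholtzxanthin 3,3'-bis(tert-butyldimethylsilyl) ether | CC1=C[C@@H](O[Si](C)(C)C(C)(C)C)CC(C)(C)\C1=C/C=C(C)/C=C/C=C(C)/C=C/C=C/C(C)=C/C=C/C(C)=C/C=C1/C(C)=C[C@@H](O[Si](C)(C)C(C)(C)C)CC1(C)C | intermediate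
16 | (3S,3'S,6E,6'E)-4',5'-didehydro-4,5'-retro-β,β-carotene-3,3'-diol (eschscholtzxanthin) | CC1=C[C@@H](O)CC(C)(C)\C1=C/C=C(C)/C=C/C=C(C)/C=C/C=C/C(C)=C/C=C/C(C)=C/C=C1/C(C)=C[C@@H](O)CC1(C)C | target

**Count**

Total steps: 8. Longest linear sequence: 8 steps (1 to 16); 3 and 11 enter as commercial materials.

**Steps most likely to fail**

1. Step 3. The phosphonium dienolate may be too sparsely populated, or its closure onto the fully substituted C1 too slow. Intermolecular Rauhut–Currier-type oligomerisation or consumption of the phosphine at the terminal alkyne would then take over. The fallback uses known chemistry (thia-Michael-initiated ring closure, sulfur oxidation, E1cB elimination), sets out from 5 and comes back at 8. PhSLi (1.2 equiv, THF, 0 °C to rt) adds 1,6 at C7, the resulting dienolate closes onto C1, and NH4Cl quench gives 3,5,5-trimethyl-4-[(2E)-3-methyl-1-(phenylsulfanyl)pent-2-en-4-yn-1-yl]cyclohex-2-en-1-one F1. Chemoselective sulfur oxidation (H2O2, catalytic (NH4)6Mo7O24, EtOH, 0 °C) gives 3,5,5-trimethyl-4-[(2E)-3-methyl-1-(phenylsulfonyl)pent-2-en-4-yn-1-yl]cyclohex-2-en-1-one F2. DBU (MeCN, rt) then removes the γ-proton at C6 and expels benzenesulfinate from C7 to give 8.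

2. Step 7. Ionisation of the doubly allylic C12–O bonds (or of the C3–OSi bonds) in the Lewis-acidic titanium medium may outrun electron transfer, leading to dehydration and oligomerisation instead of reductive elimination. The fallback splits the deoxygenation into halogenation and reductive dehalogenation, sets out from 14 and comes back at 15. PBr3/pyridine (Et2O, −30 °C) converts 14 into the bis-allylic 12,12'-dibromide of the bis-TBS ether F3 (allylic isomers of it are equally serviceable). Zinc dust (THF, 0 °C) then removes both bromines by vinylogous 1,8-dehalogenation to give 15.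

3. Step 2. The phorone trienolate may attack through its α-carbon, phorone may ring-close on itself under base, or the enynal may be lost to alkoxide addition at the alkyne terminus and to self-condensation. The fallback replaces the base-mediated condensation by a Lewis-acid vinylogous Mukaiyama aldol and a separate elimination, sets out from 3 and 2 and comes back at 5. LiN(iPr)2 and then Me3SiCl (THF, −78 °C) convert phorone 3 into trimethyl{[(3Z)-2,6-dimethylhepta-1,3,5-trien-4-yl]oxy}silane F4. BF3·OEt2-promoted γ-addition of F4 to 2 (CH2Cl2, −78 °C) gives 4, which is isolated in this variant. Acetylation (Ac2O, DMAP) gives (5E,9E)-2,6,10-trimethyl-4-oxododeca-2,5,9-trien-11-yn-8-yl acetate F5, and DBU-induced vinylogous E1cB elimination gives 5.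

**Further compounds**

F1 | step 3 | 3,5,5-trimethyl-4-[(2E)-3-methyl-1-(phenylsulfanyl)pent-2-en-4-yn-1-yl]cyclohex-2-en-1-one (diastereomer mixture) | CC1=CC(=O)CC(C)(C)C1C(Sc2ccccc2)/C=C(C)/C#C
F2 | step 3 | 3,5,5-trimethyl-4-[(2E)-3-methyl-1-(phenylsulfonyl)pent-2-en-4-yn-1-yl]cyclohex-2-en-1-one (diastereomer mixture) | CC1=CC(=O)CC(C)(C)C1C(S(=O)(=O)c2ccccc2)/C=C(C)/C#C
F3 | step 7 | 12,12'-dibromide corresponding to diol 14, 3,3'-bis-TBS ether (both C12 epimers) | CC1=C[C@@H](O[Si](C)(C)C(C)(C)C)CC(C)(C)\C1=C/C=C(C)/C=C/C(Br)/C(C)=C/C=C/C=C(C)/C(Br)/C=C/C(C)=C/C=C1/C(C)=C[C@@H](O[Si](C)(C)C(C)(C)C)CC1(C)C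
F4 | step 2 | trimethyl{[(3Z)-2,6-dimethylhepta-1,3,5-trien-4-yl]oxy}silane | C=C(C)/C=C(O[Si](C)(C)C)/C=C(C)C
F5 | step 2 | (5E,9E)-2,6,10-trimethyl-4-oxododeca-2,5,9-trien-11-yn-8-yl acetate (racemic) | CC(C)=CC(=O)/C=C(C)/CC(OC(C)=O)/C=C(C)/C#C
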